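Begin at early times and ask what the coupling partner does to the rate at which target forms in these flasks.

| flask | starting material | coupling partner | time |
|---|---|---|---|
| red | 0.600 M | 0.480 M |  |
| ochre | 0.240 M | 0.120 M |  |
| grey | 0.600 M | 1.40 M |  |
| amber | 0.300 M | 0.160 M | 7.6 h |

| run | time / h | [target] / M |
|---|---|---|
| red run | 0.30 | 0.0239 |
| red run | 0.68 | 0.0504 |
| red run | 1.5 | 0.0959 |
| red run | 3.4 | 0.1441 |
| red run | 7.6 | 0.1711 |
| ochre run | 0.30 | 0.0013 |
| ochre run | 0.68 | 0.0027 |
| ochre run | 1.5 | 5 × 10⁻⁴ |
| ochre run | 3.4 | 0.0062 |
| ochre run | 7.6 | 0.0040 |
| grey run | 0.30 | 0.1822 |
| grey run | 0.68 | 0.3146 |
| grey run | 1.5 | 0.4242 |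
| grey run | 3.4 | 0.4627 |
| grey run | 7.6 | 0.4666 |

(readings scatter by 0.002 M)

1. reaction order in [coupling partner] at the outset, round the charge of the red run, defined at two percent of the starting material turned into target
2. reaction order in [starting material] at the outset, round the charge of the red run, defined at two percent of the starting material turned into target (one fixed amount of target, the same in the runs compared)
3. target in the amber run at 7.6 h, as a share of the starting material charged

- Overall: starting material + coupling partner -> target.
- Constant volume, constant temperature.
- "The second partner" is coupling partner.
- An order is taken over about fifteen percent of the charge, up and down.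

Compare target at 0.30 h: grey holds 0.1822 M and red 0.0239 M from equal c(starting material), so this reading gives an order of 1.90 in c(coupling partner). Grey already bends by then, so commit to 2.

But the late end shows a second path: grey rises by just 0.00390 M between its last readings, though by the overall equation 0.933 M of coupling partner remains and 0.133 M of starting material never became target. So assume a competing loss, first order in starting material, and join the two ends. The selectivity between the paths then gives a share of charge ending as target: the square of c(coupling partner) over that square plus the square of c(split), the even-split concentration, at which target and loss take equal shares.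

Red reaches a share of 28.5% at 7.6 h, though it still rose by 0.0270 M over its last interval. Taking the charge for c(coupling partner) gives c(split) = 0.760 M.

Test it on ochre: the share 2.43% of its charge means 0.00584 M, against a reading of 0.0040 M with scatter 0.002 M. That agreement is loose: this one reading cannot select an order in starting material, and ochre also changes c(coupling partner), so order 1 stays my assumption. For amber, reckon 4.24%.

The forecast, reading “a competing loss of starting material”, gives orders 2 and 1 and a share of 3.9%, a little lower than mine.

The flask gives orders 2.1 and 1.1, and amber gives 4.21%.

    starting material + 2 coupling partner → target + coupling partner (0.6480 M⁻² h⁻¹)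
    starting material + coupling partner + target → 2 target (1.458 M⁻² h⁻¹)
    starting material → decomposed substrate (0.3571 h⁻¹)

At 7.6 h in amber, with target at 0.0126 M and c(coupling partner) taken as the charge less that target, the target-assisted step runs at 0.193 of the first step. Put c(split) = 0.760 M on grey: its share of 77.2% means 0.463 M, and grey reads 0.4666 M at 7.6 h.

The runs were computed for an exercise; noise was put on by code.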